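The route rests on cutting the dihydropyran ring fused to ring A at two bonds at once: the benzylic CH2–CH2 bond and the bond from the pyran oxygen to C5 (coumarin numbering). The key step exploits the ortho relationship on ring A between CH2-bearing C6 and oxygen-bearing C5: in one pot, as a formal (3+3) annulation, a benzylic Grignard reagent opens 2,2-dimethyloxirane at its CH2 and the tertiary alkoxide thus released displaces the ortho fluorine. Its precursor is a chloromethyl-substituted 2,6-difluoro-4-methoxyphenyl dioxolane, whose symmetry leaves the second fluorine where the lactone oxygen belongs. Coumarin formation with a benzofuranone and oxidative furan closure complete the coumestan.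

Key step: step 4

Assumption: 6-hydroxybenzofuran-2(3H)-one, the lactone of 2,4-dihydroxyphenylacetic acid, is taken as a catalogue compound. The target has no stereocentre, so none has to be set.

Step 1
Reactants: 1 2,6-difluoro-4-methoxybenzaldehyde
Product: 2 2-(2,6-difluoro-4-methoxyphenyl)-1,3-dioxolane
Conditions: ethylene glycol, p-TsOH (cat.), toluene, reflux, Dean–Stark trap
Reagents that add atoms: ethylene glycol, OCCO
Why: Acid-catalysed acetalisation (dioxolane protection) driven by azeotropic removal of water masks the aldehyde against the organometallic steps that follow.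

Step 2
Reactants: 2 2-(2,6-difluoro-4-methoxyphenyl)-1,3-dioxolane
Product: 5 [3-(1,3-dioxolan-2-yl)-2,4-difluoro-6-methoxyphenyl]methanol, via aryllithium 3 (not isolated), via aldehyde 4 (not isolated)
Conditions: n-BuLi, THF, −78 °C; DMF, −78 °C; then MeOH, NaBH4, 0 °C
Reagents that add atoms: N,N-dimethylformamide, CN(C)C=O
Why: Directed ortho metalation occurs at the only type of ring C–H present, flanked by fluorine and methoxy (two sites equivalent by symmetry), the aryllithium is formylated with DMF at −78 °C before it can lose LiF, and the aldehyde is reduced in the same pot (formylation followed by borohydride reduction).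

Step 3
Reactants: 5 [3-(1,3-dioxolan-2-yl)-2,4-difluoro-6-methoxyphenyl]methanol
Product: 6 2-[3-(chloromethyl)-2,6-difluoro-4-methoxyphenyl]-1,3-dioxolane
Conditions: PPh3, N-chlorosuccinimide, THF, 0 °C → rt
Reagents that add atoms: N-chlorosuccinimide, O=C1CCC(=O)N1Cl
Why: Appel-type chlorination through the alkoxyphosphonium salt converts the primary benzylic alcohol to the chloride under neutral conditions that leave the dioxolane intact.

Step 4
Reactants: 6 2-[3-(chloromethyl)-2,6-difluoro-4-methoxyphenyl]-1,3-dioxolane; 7 2,2-dimethyloxirane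
Product: 11 7-fluoro-5-methoxy-2,2-dimethylchroman-8-carbaldehyde, via benzylic Grignard reagent 8 (not isolated), via magnesium alkoxide 9 (not isolated), via chroman acetal 10 (not isolated)
Conditions: Mg, THF, 0 °C; then 7, CuBr·SMe2 (10 mol%), −30 °C → rt; then KOtBu, DMSO, 70 °C; then 2 M HCl, rt
Reagents that add atoms: water, O
Why: Magnesium inserts into the benzylic C–Cl bond of 6, the Grignard reagent 8 (as its cuprate) opens 2,2-dimethyloxirane by SN2 attack at the unsubstituted CH2, which forms the CH2–CH2 bond and releases tertiary alkoxide 9; once converted to the potassium alkoxide in DMSO, 9 attacks the fluorine-bearing arene carbon ortho to the side chain and expels fluoride (SNAr) to form the O–aryl bond, and the acid work-up unmasks the aldehyde. The closest known reaction types are the copper-catalysed opening of epoxides by benzylic Grignard reagents and the intramolecular SNAr etherification of 3-(2-fluoroaryl)propanols to chromans, run here in one pot as a formal (3+3) annulation. The dihydropyran ring closes in a 6-exo-trig mode, counting the arene C=C bond that takes up the charge in the Meisenheimer-type transition state. No stereocentre is formed. Regioselectivity of the epoxide opening is secured by the fully substituted second epoxide carbon. Site selectivity of the ring closure is secured by geometry: only the fluorine ortho to the chain is within reach (the methoxy group on the other ortho carbon is a far poorer leaving group), and the para fluorine is kept for step 5.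

Step 5
Reactants: 11 7-fluoro-5-methoxy-2,2-dimethylchroman-8-carbaldehyde
Product: 13 7-hydroxy-5-methoxy-2,2-dimethylchroman-8-carbaldehyde, via sulfonylethyl ether 12 (not isolated)
Conditions: 2-(methylsulfonyl)ethanol, NaH, DMF, 0 °C → rt; then aq. HCl
Reagents that add atoms: 2-(methylsulfonyl)ethanol, CS(=O)(=O)CCO
Why: Nucleophilic aromatic substitution of the fluorine ortho to the aldehyde by the alkoxide of 2-(methylsulfonyl)ethanol, followed by E1cB loss of methyl vinyl sulfone from ether 12, should deliver the phenol without exposing the aldehyde to hydroxide.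

Step 6
Reactants: 13 7-hydroxy-5-methoxy-2,2-dimethylchroman-8-carbaldehyde; 14 6-hydroxybenzofuran-2(3H)-one
Product: 16 3-(2,4-dihydroxyphenyl)-7-methoxycoumarin bearing a 2,2-dimethyl-3,4-dihydro-2H-pyran ring fused at C5–C6 (pyran O on C5), via benzylidene lactone 15 (not isolated)
Conditions: Et3N, EtOH, 80 °C
Reagents that add atoms: none
Why: Knoevenagel condensation of the acidic lactone CH2 of 14 with the aldehyde gives benzylidene lactone 15, whose ring A phenoxide then attacks the lactone carbonyl (translactonisation after E/Z equilibration) to give the six-membered coumarin and free the 2'-hydroxyl group.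

Step 7
Reactants: 16 3-(2,4-dihydroxyphenyl)-7-methoxycoumarin bearing a 2,2-dimethyl-3,4-dihydro-2H-pyran ring fused at C5–C6 (pyran O on C5)
Product: 17 CNP0304440.0, 9-hydroxy-3-methoxycoumestan bearing a 2,2-dimethyl-3,4-dihydro-2H-pyran ring fused at C1–C2 (pyran O on C1)
Conditions: Cu(OAc)2 (20 mol%), 1,10-phenanthroline, NaOAc, O2 (1 atm), DMF, 110 °C
Reagents that add atoms: none
Why: Copper-catalysed aerobic cross-dehydrogenative C–O coupling (oxidative cyclisation of a 2'-hydroxy-3-arylcoumarin to a coumestan) should join the 2'-oxygen to the electron-poor C4 of the coumarin, the only position it can reach, and leave the 4'-hydroxyl as the free 9-OH of the target.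

Compound list
1 | 2,6-difluoro-4-methoxybenzaldehyde | COc1cc(F)c(C=O)c(F)c1 | starting material
2 | 2-(2,6-difluoro-4-methoxyphenyl)-1,3-dioxolane | COc1cc(F)c(C2OCCO2)c(F)c1 | intermediate
3 | [3-(1,3-dioxolan-2-yl)-2,4-difluoro-6-methoxyphenyl]lithium (not isolated) | COc1cc(F)c(C2OCCO2)c(F)c1[Li] | intermediate
4 | 3-(1,3-dioxolan-2-yl)-2,4-difluoro-6-methoxybenzaldehyde (not isolated) | COc1cc(F)c(C2OCCO2)c(F)c1C=O | intermediate
5 | [3-(1,3-dioxolan-2-yl)-2,4-difluoro-6-methoxyphenyl]methanol | COc1cc(F)c(C2OCCO2)c(F)c1CO | intermediate
6 | 2-[3-(chloromethyl)-2,6-difluoro-4-methoxyphenyl]-1,3-dioxolane | COc1cc(F)c(C2OCCO2)c(F)c1CCl | intermediate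
7 | 2,2-dimethyloxirane (isobutylene oxide) | CC1(C)CO1 | starting material
8 | [3-(1,3-dioxolan-2-yl)-2,4-difluoro-6-methoxybenzyl]magnesium chloride (not isolated) | COc1cc(F)c(C2OCCO2)c(F)c1C[Mg]Cl | intermediate
9 | chloromagnesium 4-[3-(1,3-dioxolan-2-yl)-2,4-difluoro-6-methoxyphenyl]-2-methylbutan-2-olate (not isolated) | COc1cc(F)c(C2OCCO2)c(F)c1CCC(C)(C)O[Mg]Cl | intermediate
10 | 2-(7-fluoro-5-methoxy-2,2-dimethylchroman-8-yl)-1,3-dioxolane (not isolated) | COc1cc(F)c(C2OCCO2)c2c1CCC(C)(C)O2 | intermediate
11 | 7-fluoro-5-methoxy-2,2-dimethylchroman-8-carbaldehyde | COc1cc(F)c(C=O)c2c1CCC(C)(C)O2 | intermediate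
12 | 5-methoxy-2,2-dimethyl-7-[2-(methylsulfonyl)ethoxy]chroman-8-carbaldehyde (not isolated) | COc1cc(OCCS(C)(=O)=O)c(C=O)c2c1CCC(C)(C)O2 | intermediate
13 | 7-hydroxy-5-methoxy-2,2-dimethylchroman-8-carbaldehyde | COc1cc(O)c(C=O)c2c1CCC(C)(C)O2 | intermediate
14 | 6-hydroxybenzofuran-2(3H)-one | O=C1Cc2ccc(O)cc2O1 | starting material
15 | (Z)-6-hydroxy-3-[(7-hydroxy-5-methoxy-2,2-dimethylchroman-8-yl)methylidene]benzofuran-2(3H)-one (not isolated) | O=C1Oc2cc(O)ccc2/C1=C/c1c(O)cc(OC)c2CCC(C)(C)Oc12 | intermediate
16 | 3-(2,4-dihydroxyphenyl)-7-methoxycoumarin bearing a 2,2-dimethyl-3,4-dihydro-2H-pyran ring fused at C5–C6 (pyran O on C5) | COc1cc2oc(=O)c(-c3ccc(O)cc3O)cc2c2c1CCC(C)(C)O2 | intermediate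
17 | CNP0304440.0, 9-hydroxy-3-methoxycoumestan bearing a 2,2-dimethyl-3,4-dihydro-2H-pyran ring fused at C1–C2 (pyran O on C1) | COc1cc2oc(=O)c3c4ccc(O)cc4oc3c2c2c1CCC(C)(C)O2 | target

Total step count: 7
Longest linear sequence: 7 steps (1 → 17)

Steps most likely to fail

Step 4. The magnesium insertion may be eroded by Wurtz-type homocoupling of the benzylic halide. The epoxide may isomerise under the Lewis-acidic magnesium salts before the C–C bond forms. Ring closure may be slow because the arene is only weakly activated towards substitution. The fallback reverses the polarity at the benzylic carbon and sets out from 6. Alkylation of the lithium enolate of tert-butyl acetate (LiN(iPr)2, THF, −78 °C) with 6 should give tert-butyl 3-[3-(1,3-dioxolan-2-yl)-2,4-difluoro-6-methoxyphenyl]propanoate F1. Double addition of MeMgBr (THF, 0 °C → rt) should give 4-[3-(1,3-dioxolan-2-yl)-2,4-difluoro-6-methoxyphenyl]-2-methylbutan-2-ol F2. NaH in DMF at 90 °C should close the chroman by intramolecular SNAr, which comes back to the route at 10; acid hydrolysis then leads on to 11.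

Step 7. The free resorcinol-type ring D may be degraded oxidatively under aerobic copper conditions, or the C–O bond may fail to form at the hindered C4. The fallback sets out from 16 and replaces the catalytic aerobic coupling by a stoichiometric two-electron oxidation of a substrate with a single free phenol. Silylation of the less hindered 4'-hydroxyl (TBSCl, imidazole, DMF, 0 °C) should give the 4'-O-tert-butyldimethylsilyl ether of 16 F3. Oxidative cyclisation with lead tetraacetate Pb(OAc)4 (benzene, rt → 50 °C) should give the 9-O-tert-butyldimethylsilyl ether of the coumestan F4. Desilylation with Bu4NF (THF, 0 °C) comes back to the route at 17.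

Step 6. Condensation may be slow at the hindered, hydrogen-bonded and electron-rich aldehyde, and the lactone partner may undergo base-mediated ring opening and self-condensation instead. The fallback sets out from 13 and uses a Perkin–Oglialoro condensation with purchased 2,4-dihydroxyphenylacetic acid (Ac2O, Et3N, 120 °C). Here the phenols are acetylated in the flask and the coumarin closes through the aryl ester, which should give the 2',4'-di-O-acetyl derivative of 16 F5. Methanolysis of the acetates (K2CO3, MeOH, rt) comes back to the route at 16.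

Further compounds
F1 | step 4 | tert-butyl 3-[3-(1,3-dioxolan-2-yl)-2,4-difluoro-6-methoxyphenyl]propanoate | COc1cc(F)c(C2OCCO2)c(F)c1CCC(=O)OC(C)(C)C
F2 | step 4 | 4-[3-(1,3-dioxolan-2-yl)-2,4-difluoro-6-methoxyphenyl]-2-methylbutan-2-ol | COc1cc(F)c(C2OCCO2)c(F)c1CCC(C)(C)O
F3 | step 7 | 4'-O-tert-butyldimethylsilyl ether of 16 | COc1cc2oc(=O)c(-c3ccc(O[Si](C)(C)C(C)(C)C)cc3O)cc2c2c1CCC(C)(C)O2
F4 | step 7 | 9-O-tert-butyldimethylsilyl ether of 17 | COc1cc2oc(=O)c3c4ccc(O[Si](C)(C)C(C)(C)C)cc4oc3c2c2c1CCC(C)(C)O2
F5 | step 6 | 2',4'-di-O-acetyl derivative of 16 | COc1cc2oc(=O)c(-c3ccc(OC(C)=O)cc3OC(C)=O)cc2c2c1CCC(C)(C)O2
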